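Ring A (the ten-membered carbocycle C1–C10) is disconnected at C8–C9, the only ring bond whose two carbons both carry oxygen: a trans-diol lying between C7 of the trans-fused γ-lactone (ring B: O–C12–C11–C7–C6) and the C1=C10 olefin. A titanium-mediated pinacol coupling of two aldehydes closes ring A, forms C8–C9 and sets both carbinol centres at once, delivering the two angelate oxygens. The precursor is the γ-lactone with the C8 aldehyde on C7 and, on C6, a (4E,1(10)Z)-diene chain ending in the C9 enal; C15–OH is masked as a TBDPS ether, C14–OH as a PMB ether, and both aldehydes are unveiled together one step earlier.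

Key step: step 19

Remark on the structure: the target is read as 6R,7S,8S,9S (12,6α-olide, H-7α, 8β- and 9α-angelates, O8 cis to C11); both ring olefins are ring-cis (C3 cis to C6, C2 cis to C9), which makes them 4E and 1(10)E by the sequence rules in the target. Germacrane numbering is used in the text.

Assumption: monomeric formaldehyde is made by cracking paraformaldehyde; the 12,6-lactone is taken not to migrate to O8 under neutral or mildly acidic conditions, so basic work-ups are avoided whenever C8–OH is free.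

Step 1
Reactants: 1 (S)-5-(hydroxymethyl)furan-2(5H)-one
Product: 2 (S)-5-{[(tert-butyldimethylsilyl)oxy]methyl}furan-2(5H)-one
Conditions: t-BuMe2SiCl, imidazole, CH2Cl2, 0 °C → rt
Reagents that add atoms: tert-butyldimethylsilyl chloride, CC(C)(C)[Si](C)(C)Cl
Why: Imidazole-promoted silyl ether formation masks O5 for the radical step and leaves the C6 stereocentre untouched.

Step 2
Reactants: 2 (S)-5-{[(tert-butyldimethylsilyl)oxy]methyl}furan-2(5H)-one; 3 methanol
Product: 4 (4R,5S)-5-{[(tert-butyldimethylsilyl)oxy]methyl}-4-(hydroxymethyl)oxolan-2-one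
Conditions: hν (350 nm), benzophenone (0.2 equiv), degassed MeOH, rt
Reagents that add atoms: methanol (3), CO
Why: Benzophenone-sensitised photochemical conjugate addition of the hydroxymethyl radical (Giese-type radical addition) should occur at C7 anti to the C6 silyloxymethyl group, which sets the trans 6,7-relationship and brings in C8 at the alcohol level.

Step 3
Reactants: 4 (4R,5S)-5-{[(tert-butyldimethylsilyl)oxy]methyl}-4-(hydroxymethyl)oxolan-2-one
Product: 5 (4R,5S)-5-{[(tert-butyldimethylsilyl)oxy]methyl}-4-[(trityloxy)methyl]oxolan-2-one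
Conditions: Ph3CCl, Et3N, 4-(dimethylamino)pyridine (cat.), CH2Cl2, rt
Reagents that add atoms: trityl chloride, ClC(c1ccccc1)(c1ccccc1)c1ccccc1
Why: Tritylation of the primary C8 hydroxyl (SN1-type etherification) gives an achiral ether that is stable to fluoride and base and is later removed by mild acid.

Step 4
Reactants: 5 (4R,5S)-5-{[(tert-butyldimethylsilyl)oxy]methyl}-4-[(trityloxy)methyl]oxolan-2-one
Product: 6 (4R,5S)-5-(hydroxymethyl)-4-[(trityloxy)methyl]oxolan-2-one
Conditions: Bu4NF, AcOH (1:1), THF, 0 °C → rt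
Reagents that add atoms: none
Why: Buffered fluoride desilylation should free O5 selectively, the trityl ether and the lactone being inert to it.

Step 5
Reactants: 6 (4R,5S)-5-(hydroxymethyl)-4-[(trityloxy)methyl]oxolan-2-one
Product: 7 (2S,3R)-5-oxo-3-[(trityloxy)methyl]oxolane-2-carbaldehyde (C5 aldehyde)
Conditions: Dess–Martin periodinane, NaHCO3, CH2Cl2, 0 °C → rt; used at once
Reagents that add atoms: none
Why: Dess–Martin oxidation under bicarbonate buffer should give the α-acyloxy aldehyde without epimerising C6.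

Step 6
Reactants: 8 5-chloropent-1-yne; 9 methyl chloroformate
Product: 11 methyl 6-chlorohex-2-ynoate, via lithium acetylide 10 (not isolated)
Conditions: n-BuLi, THF, −78 °C; ClCO2Me, −78 → 0 °C
Reagents that add atoms: methyl chloroformate (9), COC(=O)Cl
Why: Deprotonation of the terminal alkyne and C-acylation of the acetylide with the chloroformate give the ynoate, the primary chloride being inert at −78 °C.

Step 7
Reactants: 11 methyl 6-chlorohex-2-ynoate
Product: 12 methyl (2E)-6-chloro-2-(tributylstannyl)hex-2-enoate (ester cis to the chain)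
Conditions: Bu3SnH (slow addition), Pd(PPh3)4 (2 mol %), THF, 0 °C → rt
Reagents that add atoms: tributyltin hydride, CCCC[SnH](CCCC)CCCC
Why: Hydrostannation of an ynoate catalysed by zerovalent palladium is a syn addition that places tin on the α-carbon, so the ester carbon (future C9) ends cis to the C2 chain and tin marks C10.

Step 8
Reactants: 12 methyl (2E)-6-chloro-2-(tributylstannyl)hex-2-enoate
Product: 13 (2E)-6-chloro-2-(tributylstannyl)hex-2-en-1-ol
Conditions: i-Bu2AlH (2.5 equiv), CH2Cl2, −78 °C; aq. KNaC4H4O6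
Reagents that add atoms: none
Why: Hydride reduction of the conjugated ester to the allylic alcohol leaves the vinylstannane, the olefin geometry and the alkyl chloride intact.

Step 9
Reactants: 13 (2E)-6-chloro-2-(tributylstannyl)hex-2-en-1-ol
Product: 14 tributyl[(2E)-6-chloro-1-(trityloxy)hex-2-en-2-yl]stannane
Conditions: Ph3CCl, Et3N, 4-(dimethylamino)pyridine (cat.), CH2Cl2, rt
Reagents that add atoms: trityl chloride, ClC(c1ccccc1)(c1ccccc1)c1ccccc1
Why: Tritylation gives a C9 ether that, unlike a silyl ether, cannot migrate to the neighbouring carbanion or alkoxide in the next two steps.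

Step 10
Reactants: 14 tributyl[(2E)-6-chloro-1-(trityloxy)hex-2-en-2-yl]stannane; 15 formaldehyde
Product: 17 (2Z)-6-chloro-2-[(trityloxy)methyl]hex-2-en-1-ol (C14–OH trans to the chain), via vinyllithium 16 (not isolated)
Conditions: n-BuLi, THF, −78 °C; HCHO (gas), −78 °C; H2O
Reagents that add atoms: formaldehyde (15), C=O
Why: Tin–lithium exchange proceeds with retention of olefin geometry and the vinyllithium adds to formaldehyde (1,2-addition), installing C14 trans to the C2 chain, while lithium sits trans to the chloropropyl chain and cannot cyclise onto it.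

Step 11
Reactants: 17 (2Z)-6-chloro-2-[(trityloxy)methyl]hex-2-en-1-ol
Product: 18 1-({[(2Z)-6-chloro-2-[(trityloxy)methyl]hex-2-en-1-yl]oxy}methyl)-4-methoxybenzene (C14 PMB ether, C9 trityl ether)
Conditions: NaH, 4-MeOC6H4CH2Cl, Bu4NI (cat.), THF–DMF, 0 °C → rt
Reagents that add atoms: 4-methoxybenzyl chloride, COc1ccc(CCl)cc1
Why: Williamson etherification of the primary allylic alkoxide with the benzylic chloride keeps the C9/C14 differentiation because trityl does not migrate under base.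

Step 12
Reactants: 18 1-({[(2Z)-6-chloro-2-[(trityloxy)methyl]hex-2-en-1-yl]oxy}methyl)-4-methoxybenzene
Product: 20 [(4Z)-5-{[(4-methoxybenzyl)oxy]methyl}-6-(trityloxy)hex-4-en-1-yl]triphenylphosphonium iodide, via alkyl iodide 19 (not isolated)
Conditions: NaI, PPh3, NaHCO3 (solid, trace), MeCN, reflux
Reagents that add atoms: triphenylphosphine, c1ccc(cc1)P(c1ccccc1)c1ccccc1; sodium iodide, [Na+].[I-]
Why: In-situ Finkelstein exchange followed by SN2 quaternisation of triphenylphosphine at the primary carbon C4 gives the phosphonium salt under neutral conditions.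

Step 13
Reactants: 20 [(4Z)-5-{[(4-methoxybenzyl)oxy]methyl}-6-(trityloxy)hex-4-en-1-yl]triphenylphosphonium iodide; 21 ethyl formate
Product: 23 (5Z)-6-{[(4-methoxybenzyl)oxy]methyl}-2-(triphenyl-λ5-phosphanylidene)-7-(trityloxy)hept-5-enal, via phosphonium ylide 22 (not isolated)
Conditions: NaN(SiMe3)2 (2.1 equiv), THF, −78 → 0 °C; HCO2Et, −78 °C → rt
Reagents that add atoms: ethyl formate (21), CCOC=O
Why: C-Formylation of the non-stabilised ylide with a formate ester (acylation of a phosphorus ylide) followed by loss of the second α-proton should give the formyl-stabilised ylide, bringing in C15 at the aldehyde level.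

Step 14
Reactants: 7 (2S,3R)-5-oxo-3-[(trityloxy)methyl]oxolane-2-carbaldehyde; 23 (5Z)-6-{[(4-methoxybenzyl)oxy]methyl}-2-(triphenyl-λ5-phosphanylidene)-7-(trityloxy)hept-5-enal
Product: 24 (2E)-2-[(3Z)-4-{[(4-methoxybenzyl)oxy]methyl}-5-(trityloxy)pent-3-en-1-yl]-3-{(2R,3R)-5-oxo-3-[(trityloxy)methyl]oxolan-2-yl}prop-2-enal (C15 enal)
Conditions: PhMe, 80 °C
Reagents that add atoms: none
Why: Wittig olefination with an α-substituted formyl-stabilised ylide is E-selective, which places C6 cis to C3 and trans to the C15 aldehyde, and the weakly basic ylide should spare the C6 stereocentre.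

Step 15
Reactants: 24 (2E)-2-[(3Z)-4-{[(4-methoxybenzyl)oxy]methyl}-5-(trityloxy)pent-3-en-1-yl]-3-{(2R,3R)-5-oxo-3-[(trityloxy)methyl]oxolan-2-yl}prop-2-enal
Product: 25 (4R,5R)-5-[(1E,5Z)-2-(hydroxymethyl)-6-{[(4-methoxybenzyl)oxy]methyl}-7-(trityloxy)hepta-1,5-dien-1-yl]-4-[(trityloxy)methyl]oxolan-2-one
Conditions: NaBH4, CeCl3·7H2O, MeOH–THF, −30 °C
Reagents that add atoms: none
Why: Luche reduction should reduce the enal in 1,2-fashion and leave the γ-lactone untouched at low temperature.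

Step 16
Reactants: 25 (4R,5R)-5-[(1E,5Z)-2-(hydroxymethyl)-6-{[(4-methoxybenzyl)oxy]methyl}-7-(trityloxy)hepta-1,5-dien-1-yl]-4-[(trityloxy)methyl]oxolan-2-one
Product: 26 (4R,5R)-5-[(1E,5Z)-2-{[(tert-butyldiphenylsilyl)oxy]methyl}-6-{[(4-methoxybenzyl)oxy]methyl}-7-(trityloxy)hepta-1,5-dien-1-yl]-4-[(trityloxy)methyl]oxolan-2-one
Conditions: t-BuPh2SiCl, imidazole, CH2Cl2, 0 °C → rt
Reagents that add atoms: tert-butyldiphenylsilyl chloride, CC(C)(C)[Si](Cl)(c1ccccc1)c1ccccc1
Why: Silylation of the primary allylic alcohol installs a TBDPS ether, chosen because it survives the acid steps that later remove the trityl groups and the acetonide.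

Step 17
Reactants: 26 (4R,5R)-5-[(1E,5Z)-2-{[(tert-butyldiphenylsilyl)oxy]methyl}-6-{[(4-methoxybenzyl)oxy]methyl}-7-(trityloxy)hepta-1,5-dien-1-yl]-4-[(trityloxy)methyl]oxolan-2-one
Product: 27 (4R,5R)-5-[(1E,5E)-2-{[(tert-butyldiphenylsilyl)oxy]methyl}-7-hydroxy-6-{[(4-methoxybenzyl)oxy]methyl}hepta-1,5-dien-1-yl]-4-(hydroxymethyl)oxolan-2-one (C8,C9-diol)
Conditions: TsOH·H2O (cat.), MeOH–CH2Cl2, 0 °C → rt
Reagents that add atoms: none
Why: Acid-catalysed methanolysis (SN1 detritylation) should remove both trityl ethers at once, while the TBDPS and PMB ethers and the lactone are stable to catalytic acid.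

Step 18
Reactants: 27 (4R,5R)-5-[(1E,5E)-2-{[(tert-butyldiphenylsilyl)oxy]methyl}-7-hydroxy-6-{[(4-methoxybenzyl)oxy]methyl}hepta-1,5-dien-1-yl]-4-(hydroxymethyl)oxolan-2-one
Product: 28 (2R,3S)-2-[(1E,5Z)-2-{[(tert-butyldiphenylsilyl)oxy]methyl}-6-formyl-7-[(4-methoxybenzyl)oxy]hepta-1,5-dien-1-yl]-5-oxooxolane-3-carbaldehyde (C8/C9 dialdehyde)
Conditions: Dess–Martin periodinane (3 equiv), NaHCO3, CH2Cl2, 0 °C; used within hours
Reagents that add atoms: none
Why: Double Dess–Martin oxidation under buffered, amine-free conditions should convert the alkyl and the allylic primary alcohol into the two aldehydes without isomerising the (Z)-enal or eliminating the β-acyloxy aldehyde.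

Step 19
Reactants: 28 (2R,3S)-2-[(1E,5Z)-2-{[(tert-butyldiphenylsilyl)oxy]methyl}-6-formyl-7-[(4-methoxybenzyl)oxy]hepta-1,5-dien-1-yl]-5-oxooxolane-3-carbaldehyde
Product: 30 (3aR,4S,5S,6Z,10E,11aR)-10-{[(tert-butyldiphenylsilyl)oxy]methyl}-4,5-dihydroxy-6-{[(4-methoxybenzyl)oxy]methyl}-3a,4,5,8,9,11a-hexahydrocyclodeca[b]furan-2(3H)-one (8β,9α-diol), via titanium diolate 29 (not isolated)
Conditions: TiCl3(DME)1.5 (12 equiv), Zn–Cu (30 equiv), DME, reflux 2 h, then 25 °C; 28 in DME by syringe pump over 30 h (final 2 mM); pH 7 buffer, Celite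
Reagents that add atoms: none
Why: Low-valent titanium transfers one electron to each aldehyde, the two titanium-bound ketyl radicals combine carbon to carbon to the titanium diolate 29, and neutral hydrolysis frees the diol, no deoxygenation to the olefin being expected at 25 °C. The closest known reaction is the McMurry-type intramolecular pinacol coupling of dialdehydes to medium- and large-ring 1,2-diols. Ring A is closed in a ten-membered mode by ketyl–ketyl union under high dilution, the trans-fused lactone (ring B) and the two ring-cis trisubstituted olefins (C4=C5, C1=C10) leaving few freely rotating bonds in the chain. The C8 face is selected by the adjacent C7 stereocentre of the rigid lactone, which should place O8 cis to C11 (8S), and C9 is set relative to C8 on the titanium diolate, which in a ten-membered ring should favour the trans (threo) diol (9S). The step needs 1,2-coupling at the enal carbon C9 and not at C1, retention of the (Z)-enal geometry and the threo diol; oxygen-bound titanium keeps the spin at C9, coupling through C1 would give a strained eight-membered ring, and the enal is made immediately before use.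

Step 20
Reactants: 30 (3aR,4S,5S,6Z,10E,11aR)-10-{[(tert-butyldiphenylsilyl)oxy]methyl}-4,5-dihydroxy-6-{[(4-methoxybenzyl)oxy]methyl}-3a,4,5,8,9,11a-hexahydrocyclodeca[b]furan-2(3H)-one
Product: 31 8,9-O-isopropylidene acetal (acetonide) of 30
Conditions: CH2=C(OMe)CH3, pyridinium p-toluenesulfonate (cat.), CH2Cl2, 0 °C → rt
Reagents that add atoms: 2-methoxypropene, COC(C)=C
Why: Acid-catalysed ketalisation ties the trans-diol into a dioxolane, which also keeps O8 away from the lactone carbonyl during the enolate chemistry.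

Step 21
Reactants: 31 8,9-O-isopropylidene acetal of 30; 32 N,N-dimethylmethyleneiminium iodide (Eschenmoser's salt)
Product: 36 11(13)-methylene lactone acetonide (3-methylidene derivative of 31), via lithium enolate 33 (not isolated), via Mannich base 34 (not isolated), via ammonium iodide 35 (not isolated)
Conditions: LiN(iPr)2, THF, −78 °C; CH2=NMe2+ I−, −78 °C → rt; then MeI, MeOH, rt; then aq. NaHCO3, CH2Cl2
Reagents that add atoms: Eschenmoser's salt (32), C=[N+](C)C.[I-]
Why: Lithium enolate formation and Mannich reaction with Eschenmoser's salt, then exhaustive methylation and Hofmann-type β-elimination, should give the α-methylene lactone, C11 becoming sp2 so that its transient configuration does not matter.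

Step 22
Reactants: 36 11(13)-methylene lactone acetonide
Product: 37 (3aR,4S,5S,6Z,10E,11aR)-10-{[(tert-butyldiphenylsilyl)oxy]methyl}-4,5-dihydroxy-6-{[(4-methoxybenzyl)oxy]methyl}-3-methylidene-3a,4,5,8,9,11a-hexahydrocyclodeca[b]furan-2(3H)-one
Conditions: AcOH–H2O–THF (3:1:1), 40 °C
Reagents that add atoms: none
Why: Mild aqueous acid hydrolysis should open the strained trans-fused acetonide, while the TBDPS and PMB ethers and the methylene lactone tolerate aqueous acetic acid.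

Step 23
Reactants: 37 (3aR,4S,5S,6Z,10E,11aR)-10-{[(tert-butyldiphenylsilyl)oxy]methyl}-4,5-dihydroxy-6-{[(4-methoxybenzyl)oxy]methyl}-3-methylidene-3a,4,5,8,9,11a-hexahydrocyclodeca[b]furan-2(3H)-one; 38 angelic acid
Product: 40 (3aS,4S,5S,6Z,10E,11aR)-10-{[(tert-butyldiphenylsilyl)oxy]methyl}-6-{[(4-methoxybenzyl)oxy]methyl}-3-methylidene-2-oxo-2,3,3a,4,5,8,9,11a-octahydrocyclodeca[b]furan-4,5-diyl bis[(2Z)-2-methylbut-2-enoate], via mixed anhydride 39 (not isolated)
Conditions: angelic acid (6 equiv), 2,4,6-Cl3C6H2COCl, Et3N, PhMe, rt, 2 h; then 37, 75 °C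
Reagents that add atoms: angelic acid (38), C/C=C(/C)C(=O)O
Why: Yamaguchi-type esterification through the preformed mixed anhydride without nucleophilic catalyst should acylate both secondary hydroxyls and is the variant known to keep the (Z)-geometry of angelates.

Step 24
Reactants: 40 the C14-PMB, C15-TBDPS bis-angelate
Product: 41 (3aS,4S,5S,6Z,10E,11aR)-10-{[(tert-butyldiphenylsilyl)oxy]methyl}-6-(hydroxymethyl)-3-methylidene-2-oxo-2,3,3a,4,5,8,9,11a-octahydrocyclodeca[b]furan-4,5-diyl bis[(2Z)-2-methylbut-2-enoate]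
Conditions: DDQ, CH2Cl2–pH 7 buffer (10:1), 0 °C
Reagents that add atoms: none
Why: Oxidative cleavage of the PMB ether by DDQ (hydride abstraction, then hydrolysis of the oxocarbenium ion) is orthogonal to the silyl ether, the esters and the methylene lactone.

Step 25
Reactants: 41 the C14 alcohol
Product: 42 (3aS,4S,5S,6E,10E,11aR)-10-{[(tert-butyldiphenylsilyl)oxy]methyl}-6-formyl-3-methylidene-2-oxo-2,3,3a,4,5,8,9,11a-octahydrocyclodeca[b]furan-4,5-diyl bis[(2Z)-2-methylbut-2-enoate]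
Conditions: MnO2 (activated), CH2Cl2, rt
Reagents that add atoms: none
Why: Allylic oxidation with MnO2 should give the enal with C14 trans to C2, the stable geometry already fixed by the olefin, without delay that would allow acyl migration from O9.

Step 26
Reactants: 42 the C14 aldehyde, C15-TBDPS ether
Product: 43 CNP0139154.1, (3aS,4S,5S,6E,10E,11aR)-6-formyl-10-(hydroxymethyl)-3-methylidene-2-oxo-2,3,3a,4,5,8,9,11a-octahydrocyclodeca[b]furan-4,5-diyl bis[(2Z)-2-methylbut-2-enoate]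
Conditions: HF·pyridine, pyridine, THF, 0 °C → rt
Reagents that add atoms: none
Why: Buffered fluoride desilylation should free the C15 allylic alcohol without touching the angelates, the enal or the methylene lactone.

Compound list
1 | (S)-5-(hydroxymethyl)furan-2(5H)-one | O=C1C=C[C@@H](CO)O1 | starting material
2 | (S)-5-{[(tert-butyldimethylsilyl)oxy]methyl}furan-2(5H)-one | O=C1C=C[C@@H](CO[Si](C)(C)C(C)(C)C)O1 | intermediate
3 | methanol | CO | starting material
4 | (4R,5S)-5-{[(tert-butyldimethylsilyl)oxy]methyl}-4-(hydroxymethyl)oxolan-2-one | OC[C@H]1CC(=O)O[C@@H]1CO[Si](C)(C)C(C)(C)C | intermediate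
5 | (4R,5S)-5-{[(tert-butyldimethylsilyl)oxy]methyl}-4-[(trityloxy)methyl]oxolan-2-one | C(c1ccccc1)(c1ccccc1)(c1ccccc1)OC[C@H]1CC(=O)O[C@@H]1CO[Si](C)(C)C(C)(C)C | intermediate
6 | (4R,5S)-5-(hydroxymethyl)-4-[(trityloxy)methyl]oxolan-2-one | C(c1ccccc1)(c1ccccc1)(c1ccccc1)OC[C@H]1CC(=O)O[C@@H]1CO | intermediate
7 | (2S,3R)-5-oxo-3-[(trityloxy)methyl]oxolane-2-carbaldehyde | C(c1ccccc1)(c1ccccc1)(c1ccccc1)OC[C@H]1CC(=O)O[C@@H]1C=O | intermediate
8 | 5-chloropent-1-yne | C#CCCCCl | starting material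
9 | methyl chloroformate | COC(=O)Cl | starting material
10 | (5-chloropent-1-yn-1-yl)lithium | [Li]C#CCCCCl | intermediate (not isolated)
11 | methyl 6-chlorohex-2-ynoate | COC(=O)C#CCCCCl | intermediate
12 | methyl (2E)-6-chloro-2-(tributylstannyl)hex-2-enoate | COC(=O)/C(=C\CCCCl)[Sn](CCCC)(CCCC)CCCC | intermediate
13 | (2E)-6-chloro-2-(tributylstannyl)hex-2-en-1-ol | OC/C(=C\CCCCl)[Sn](CCCC)(CCCC)CCCC | intermediate
14 | tributyl[(2E)-6-chloro-1-(trityloxy)hex-2-en-2-yl]stannane | C(c1ccccc1)(c1ccccc1)(c1ccccc1)OC/C(=C\CCCCl)[Sn](CCCC)(CCCC)CCCC | intermediate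
15 | formaldehyde (monomer from paraformaldehyde) | C=O | starting material
16 | [(2Z)-6-chloro-1-(trityloxy)hex-2-en-2-yl]lithium | [Li]/C(COC(c1ccccc1)(c1ccccc1)c1ccccc1)=C/CCCCl | intermediate (not isolated)
17 | (2Z)-6-chloro-2-[(trityloxy)methyl]hex-2-en-1-ol | OC/C(COC(c1ccccc1)(c1ccccc1)c1ccccc1)=C/CCCCl | intermediate
18 | 1-({[(2Z)-6-chloro-2-[(trityloxy)methyl]hex-2-en-1-yl]oxy}methyl)-4-methoxybenzene | COc1ccc(COC/C(COC(c2ccccc2)(c2ccccc2)c2ccccc2)=C/CCCCl)cc1 | intermediate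
19 | 1-({[(2Z)-6-iodo-2-[(trityloxy)methyl]hex-2-en-1-yl]oxy}methyl)-4-methoxybenzene | COc1ccc(COC/C(COC(c2ccccc2)(c2ccccc2)c2ccccc2)=C/CCCI)cc1 | intermediate (not isolated)
20 | [(4Z)-5-{[(4-methoxybenzyl)oxy]methyl}-6-(trityloxy)hex-4-en-1-yl]triphenylphosphonium iodide | COc1ccc(COC/C(COC(c2ccccc2)(c2ccccc2)c2ccccc2)=C/CCC[P+](c2ccccc2)(c2ccccc2)c2ccccc2)cc1.[I-] | intermediate
21 | ethyl formate | CCOC=O | starting material
22 | [(4Z)-5-{[(4-methoxybenzyl)oxy]methyl}-6-(trityloxy)hex-4-en-1-ylidene]triphenyl-λ5-phosphane | COc1ccc(COC/C(COC(c2ccccc2)(c2ccccc2)c2ccccc2)=C/CCC=P(c2ccccc2)(c2ccccc2)c2ccccc2)cc1 | intermediate (not isolated)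
23 | (5Z)-6-{[(4-methoxybenzyl)oxy]methyl}-2-(triphenyl-λ5-phosphanylidene)-7-(trityloxy)hept-5-enal | COc1ccc(COC/C(COC(c2ccccc2)(c2ccccc2)c2ccccc2)=C/CCC(C=O)=P(c2ccccc2)(c2ccccc2)c2ccccc2)cc1 | intermediate
24 | (2E)-2-[(3Z)-4-{[(4-methoxybenzyl)oxy]methyl}-5-(trityloxy)pent-3-en-1-yl]-3-{(2R,3R)-5-oxo-3-[(trityloxy)methyl]oxolan-2-yl}prop-2-enal | C(c1ccccc1)(c1ccccc1)(c1ccccc1)OC[C@H]1CC(=O)O[C@@H]1/C=C(/C=O)CC/C=C(/COCc1ccc(OC)cc1)COC(c1ccccc1)(c1ccccc1)c1ccccc1 | intermediate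
25 | (4R,5R)-5-[(1E,5Z)-2-(hydroxymethyl)-6-{[(4-methoxybenzyl)oxy]methyl}-7-(trityloxy)hepta-1,5-dien-1-yl]-4-[(trityloxy)methyl]oxolan-2-one | C(c1ccccc1)(c1ccccc1)(c1ccccc1)OC[C@H]1CC(=O)O[C@@H]1/C=C(/CO)CC/C=C(/COCc1ccc(OC)cc1)COC(c1ccccc1)(c1ccccc1)c1ccccc1 | intermediate
26 | (4R,5R)-5-[(1E,5Z)-2-{[(tert-butyldiphenylsilyl)oxy]methyl}-6-{[(4-methoxybenzyl)oxy]methyl}-7-(trityloxy)hepta-1,5-dien-1-yl]-4-[(trityloxy)methyl]oxolan-2-one | C(c1ccccc1)(c1ccccc1)(c1ccccc1)OC[C@H]1CC(=O)O[C@@H]1/C=C(/CO[Si](c1ccccc1)(c1ccccc1)C(C)(C)C)CC/C=C(/COCc1ccc(OC)cc1)COC(c1ccccc1)(c1ccccc1)c1ccccc1 | intermediate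
27 | (4R,5R)-5-[(1E,5E)-2-{[(tert-butyldiphenylsilyl)oxy]methyl}-7-hydroxy-6-{[(4-methoxybenzyl)oxy]methyl}hepta-1,5-dien-1-yl]-4-(hydroxymethyl)oxolan-2-one | OC[C@H]1CC(=O)O[C@@H]1/C=C(/CO[Si](c1ccccc1)(c1ccccc1)C(C)(C)C)CC/C=C(/COCc1ccc(OC)cc1)CO | intermediate
28 | (2R,3S)-2-[(1E,5Z)-2-{[(tert-butyldiphenylsilyl)oxy]methyl}-6-formyl-7-[(4-methoxybenzyl)oxy]hepta-1,5-dien-1-yl]-5-oxooxolane-3-carbaldehyde | O=C[C@H]1CC(=O)O[C@@H]1/C=C(/CO[Si](c1ccccc1)(c1ccccc1)C(C)(C)C)CC/C=C(/COCc1ccc(OC)cc1)C=O | intermediate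
29 | titanium diolate of 30 (drawn as the cyclic dichlorotitanium 8,9-diolate) | C1C(=O)O[C@@H]2/C=C(/CO[Si](c3ccccc3)(c3ccccc3)C(C)(C)C)CC/C=C(/COCc3ccc(OC)cc3)[C@H](O4)[C@@H](O[Ti]4(Cl)Cl)[C@@H]12 | intermediate (not isolated)
30 | (3aR,4S,5S,6Z,10E,11aR)-10-{[(tert-butyldiphenylsilyl)oxy]methyl}-4,5-dihydroxy-6-{[(4-methoxybenzyl)oxy]methyl}-3a,4,5,8,9,11a-hexahydrocyclodeca[b]furan-2(3H)-one | C1C(=O)O[C@@H]2/C=C(/CO[Si](c3ccccc3)(c3ccccc3)C(C)(C)C)CC/C=C(/COCc3ccc(OC)cc3)[C@H](O)[C@@H](O)[C@@H]12 | intermediate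
31 | 8,9-O-isopropylidene acetal (acetonide) of 30 | C1C(=O)O[C@@H]2/C=C(/CO[Si](c3ccccc3)(c3ccccc3)C(C)(C)C)CC/C=C(/COCc3ccc(OC)cc3)[C@H](O4)[C@@H](OC4(C)C)[C@@H]12 | intermediate
32 | N,N-dimethylmethyleneiminium iodide (Eschenmoser's salt) | C=[N+](C)C.[I-] | starting material
33 | lithium enolate of 31 | C1=C(O[Li])O[C@@H]2/C=C(/CO[Si](c3ccccc3)(c3ccccc3)C(C)(C)C)CC/C=C(/COCc3ccc(OC)cc3)[C@H](O4)[C@@H](OC4(C)C)[C@@H]12 | intermediate (not isolated)
34 | 11-[(dimethylamino)methyl] lactone (Mannich base) of 31, C11 epimers | CN(C)CC1C(=O)O[C@@H]2/C=C(/CO[Si](c3ccccc3)(c3ccccc3)C(C)(C)C)CC/C=C(/COCc3ccc(OC)cc3)[C@H](O4)[C@@H](OC4(C)C)[C@@H]12 | intermediate (not isolated)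
35 | 11-[(trimethylammonio)methyl] lactone iodide of 31, C11 epimers | C[N+](C)(C)CC1C(=O)O[C@@H]2/C=C(/CO[Si](c3ccccc3)(c3ccccc3)C(C)(C)C)CC/C=C(/COCc3ccc(OC)cc3)[C@H](O4)[C@@H](OC4(C)C)[C@@H]12.[I-] | intermediate (not isolated)
36 | 11(13)-methylene lactone acetonide (3-methylidene derivative of 31) | C=C1C(=O)O[C@@H]2/C=C(/CO[Si](c3ccccc3)(c3ccccc3)C(C)(C)C)CC/C=C(/COCc3ccc(OC)cc3)[C@H](O4)[C@@H](OC4(C)C)[C@@H]12 | intermediate
37 | (3aR,4S,5S,6Z,10E,11aR)-10-{[(tert-butyldiphenylsilyl)oxy]methyl}-4,5-dihydroxy-6-{[(4-methoxybenzyl)oxy]methyl}-3-methylidene-3a,4,5,8,9,11a-hexahydrocyclodeca[b]furan-2(3H)-one | C=C1C(=O)O[C@@H]2/C=C(/CO[Si](c3ccccc3)(c3ccccc3)C(C)(C)C)CC/C=C(/COCc3ccc(OC)cc3)[C@H](O)[C@@H](O)[C@@H]12 | intermediate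
38 | angelic acid, (2Z)-2-methylbut-2-enoic acid | C/C=C(/C)C(=O)O | starting material
39 | (2Z)-2-methylbut-2-enoic 2,4,6-trichlorobenzoic anhydride | C/C=C(/C)C(=O)OC(=O)c1c(Cl)cc(Cl)cc1Cl | intermediate (not isolated)
40 | (3aS,4S,5S,6Z,10E,11aR)-10-{[(tert-butyldiphenylsilyl)oxy]methyl}-6-{[(4-methoxybenzyl)oxy]methyl}-3-methylidene-2-oxo-2,3,3a,4,5,8,9,11a-octahydrocyclodeca[b]furan-4,5-diyl bis[(2Z)-2-methylbut-2-enoate] | C=C1C(=O)O[C@@H]2/C=C(/CO[Si](c3ccccc3)(c3ccccc3)C(C)(C)C)CC/C=C(/COCc3ccc(OC)cc3)[C@H](OC(=O)/C(C)=C\C)[C@@H](OC(=O)/C(C)=C\C)[C@@H]12 | intermediate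
41 | (3aS,4S,5S,6Z,10E,11aR)-10-{[(tert-butyldiphenylsilyl)oxy]methyl}-6-(hydroxymethyl)-3-methylidene-2-oxo-2,3,3a,4,5,8,9,11a-octahydrocyclodeca[b]furan-4,5-diyl bis[(2Z)-2-methylbut-2-enoate] | C=C1C(=O)O[C@@H]2/C=C(/CO[Si](c3ccccc3)(c3ccccc3)C(C)(C)C)CC/C=C(/CO)[C@H](OC(=O)/C(C)=C\C)[C@@H](OC(=O)/C(C)=C\C)[C@@H]12 | intermediate
42 | (3aS,4S,5S,6E,10E,11aR)-10-{[(tert-butyldiphenylsilyl)oxy]methyl}-6-formyl-3-methylidene-2-oxo-2,3,3a,4,5,8,9,11a-octahydrocyclodeca[b]furan-4,5-diyl bis[(2Z)-2-methylbut-2-enoate] | C=C1C(=O)O[C@@H]2/C=C(/CO[Si](c3ccccc3)(c3ccccc3)C(C)(C)C)CC/C=C(/C=O)[C@H](OC(=O)/C(C)=C\C)[C@@H](OC(=O)/C(C)=C\C)[C@@H]12 | intermediate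
43 | CNP0139154.1, (3aS,4S,5S,6E,10E,11aR)-6-formyl-10-(hydroxymethyl)-3-methylidene-2-oxo-2,3,3a,4,5,8,9,11a-octahydrocyclodeca[b]furan-4,5-diyl bis[(2Z)-2-methylbut-2-enoate] | C=C1C(=O)O[C@@H]2/C=C(/CO)CC/C=C(/C=O)[C@H](OC(=O)/C(C)=C\C)[C@@H](OC(=O)/C(C)=C\C)[C@@H]12 | target

Total step count: 26 steps.
Longest linear sequence: 21 steps (steps 6–13, then 14–26); the lactone branch (steps 1–5) joins at step 14.

Steps most likely to fail

1. Step 19 (pinacol ring closure). The two ketyls may unite with the wrong relative configuration at C9, giving the cis-8,9-diol, while intermolecular coupling competes. The fallback sets out from 28 and accepts the ring closure with the C9 configuration it delivers, then sets C9 by reagent control. The 9-epimeric cis-diol F1 would be oxidised at its allylic carbinol only (MnO2, CH2Cl2, rt) to the α-hydroxy enone F2. This C9 ketone would be reduced by Corey–Bakshi–Shibata reduction with BH3·SMe2 and (S)-1-methyl-3,3-diphenyltetrahydro-1H,3H-pyrrolo[1,2-c][1,3,2]oxazaborole. The (S)-catalyst is expected to give 9S if the alkenyl group acts as the large substituent; otherwise its enantiomer would be used. The sequence comes back to the route at 30.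

2. Step 23 (bis-angeloylation). Acylation of the second, hindered hydroxyl may stall, and prolonged heating may isomerise the angeloyl unit to tigloyl. The fallback sets out from 37 and builds the (Z)-olefin of each ester on the molecule instead of transferring a preformed (Z)-acyl group. Both hydroxyls would be esterified with 2-[bis(2,2,2-trifluoroethoxy)phosphoryl]propanoic acid (N,N'-dicyclohexylcarbodiimide, 4-(dimethylamino)pyridine cat., CH2Cl2) to the bis(phosphonopropionate) F7. Still–Gennari olefination with acetaldehyde (KN(SiMe3)2, 18-crown-6, THF, −78 °C) should then give the two (Z)-2-methylbut-2-enoates. The sequence comes back to the route at 40.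

3. Step 14 (Wittig olefination with the formyl ylide). The weakly nucleophilic formyl-stabilised ylide may react slowly at 80 °C, which would allow epimerisation at C6 of the α-acyloxy aldehyde. The fallback sets out from 20 and 7 and uses a more reactive ester-stabilised ylide. Salt 20 would be deprotonated (NaN(SiMe3)2, 2 equiv) and the ylide acylated with allyl chloroformate to the allyl ester ylide F3. This would react with 7 at rt in CH2Cl2 (E-selective Wittig) to the allyl enoate F4. Deallylation with Pd(PPh3)4 and morpholine would give the enoic acid F5. Activation as the mixed carbonic anhydride F6 (i-BuOCOCl, N-methylmorpholine, THF, −15 °C) and reduction with NaBH4 in THF–H2O should give the allylic alcohol without touching the lactone. The sequence comes back to the route at 25.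

Further compounds
F1 | step 19 | (3aR,4S,5R,6Z,10E,11aR)-10-{[(tert-butyldiphenylsilyl)oxy]methyl}-4,5-dihydroxy-6-{[(4-methoxybenzyl)oxy]methyl}-3a,4,5,8,9,11a-hexahydrocyclodeca[b]furan-2(3H)-one (9-epimer of 30, cis-8,9-diol) | C1C(=O)O[C@@H]2/C=C(/CO[Si](c3ccccc3)(c3ccccc3)C(C)(C)C)CC/C=C(/COCc3ccc(OC)cc3)[C@@H](O)[C@@H](O)[C@@H]12
F2 | step 19 | C9 ketone (8-hydroxy-9-oxo analogue of 30, α-hydroxy enone) | C1C(=O)O[C@@H]2/C=C(/CO[Si](c3ccccc3)(c3ccccc3)C(C)(C)C)CC/C=C(/COCc3ccc(OC)cc3)C(=O)[C@@H](O)[C@@H]12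
F3 | step 14 | allyl (5Z)-6-{[(4-methoxybenzyl)oxy]methyl}-2-(triphenyl-λ5-phosphanylidene)-7-(trityloxy)hept-5-enoate | C=CCOC(=O)C(CC/C=C(/COCc1ccc(OC)cc1)COC(c1ccccc1)(c1ccccc1)c1ccccc1)=P(c1ccccc1)(c1ccccc1)c1ccccc1
F4 | step 14 | allyl (2E)-2-[(3Z)-4-{[(4-methoxybenzyl)oxy]methyl}-5-(trityloxy)pent-3-en-1-yl]-3-{(2R,3R)-5-oxo-3-[(trityloxy)methyl]oxolan-2-yl}prop-2-enoate | C(c1ccccc1)(c1ccccc1)(c1ccccc1)OC[C@H]1CC(=O)O[C@@H]1/C=C(/C(=O)OCC=C)CC/C=C(/COCc1ccc(OC)cc1)COC(c1ccccc1)(c1ccccc1)c1ccccc1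
F5 | step 14 | (2E)-2-[(3Z)-4-{[(4-methoxybenzyl)oxy]methyl}-5-(trityloxy)pent-3-en-1-yl]-3-{(2R,3R)-5-oxo-3-[(trityloxy)methyl]oxolan-2-yl}prop-2-enoic acid | C(c1ccccc1)(c1ccccc1)(c1ccccc1)OC[C@H]1CC(=O)O[C@@H]1/C=C(/C(=O)O)CC/C=C(/COCc1ccc(OC)cc1)COC(c1ccccc1)(c1ccccc1)c1ccccc1
F6 | step 14 | mixed isobutyl carbonic anhydride of F5 | C(c1ccccc1)(c1ccccc1)(c1ccccc1)OC[C@H]1CC(=O)O[C@@H]1/C=C(/C(=O)OC(=O)OCC(C)C)CC/C=C(/COCc1ccc(OC)cc1)COC(c1ccccc1)(c1ccccc1)c1ccccc1
F7 | step 23 | 8,9-bis{2-[bis(2,2,2-trifluoroethoxy)phosphoryl]propanoate} of 37 (epimers at the phosphonate-bearing carbons) | C=C1C(=O)O[C@@H]2/C=C(/CO[Si](c3ccccc3)(c3ccccc3)C(C)(C)C)CC/C=C(/COCc3ccc(OC)cc3)[C@H](OC(=O)C(C)P(=O)(OCC(F)(F)F)OCC(F)(F)F)[C@@H](OC(=O)C(C)P(=O)(OCC(F)(F)F)OCC(F)(F)F)[C@@H]12
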